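**Retrosynthetic overview**

1. Ring C (the 3-hydroxy-4-pyranone) is formed last, by Algar–Flynn–Oyamada oxidation of a 2'-hydroxychalcone; the chalcone comes from a Claisen–Schmidt condensation of a ring A acetophenone with a ring B chromene aldehyde, and three methoxymethyl (MOM) ethers are the only protecting groups.
2. The dimethylpyran ring on ring B is cut at O1–C2 and C3–C4 (chromene numbering), giving a 5-bromo-3-(MOM-oxy)salicylaldehyde and 2-methylprop-1-enylboronic acid; one amine-promoted cascade (Petasis borono-Mannich transfer, amine loss, oxa-6π electrocyclization) joins them.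
3. Enabling feature: on ring B the oxygen on C-4' sits ortho to C-5', the carbon that carries the future C4. This hydroxy/formyl pair lets the phenol oxygen tether boron and deliver the alkenyl CH to the iminium carbon, then expel the amine to an ortho-quinone methide whose O=C–C=C–C=C array closes onto the CMe2 terminus.
4. The 8-(1,1-dimethylallyl) group comes from an aromatic Claisen rearrangement of the 4-O-prenyl ether of 2,4,6-trihydroxyacetophenone, in which both ortho carbons are equivalent and the para carbon is blocked.
5. Ring order: rings A and B are bought as benzenes; the pyran ring on ring B is closed first, ring C second; global MOM removal ends the route.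

Key step: step 6

Remark on the chemistry: the target has no stereocentre, so the only stereochemical element on the route is the (E) double bond of the chalcone; stereocentres in transient intermediates are racemic and are erased.

**Route**

Step 1
Reactants: 1 2,4,6-trihydroxyacetophenone; 2 prenyl bromide (1-bromo-3-methylbut-2-ene)
Product: 3 1-[2,6-dihydroxy-4-(3-methylbut-2-enoxy)phenyl]ethanone
Conditions: K2CO3 (1.1 equiv), acetone, reflux
Reagents that add atoms: none
Why: Williamson ether synthesis in which the 4-OH, the most acidic hydroxyl and the only one not tied to the acetyl group by hydrogen bonding, should be alkylated as its monophenoxide, with the weak base in acetone favouring O- over C-prenylation.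

Step 2
Reactants: 3 1-[2,6-dihydroxy-4-(3-methylbut-2-enoxy)phenyl]ethanone
Product: 5 1-[2,4,6-trihydroxy-3-(2-methylbut-3-en-2-yl)phenyl]ethanone, via cyclohexadienone 4 (not isolated)
Conditions: PhNEt2, 185 °C, argon
Reagents that add atoms: none
Why: Aromatic Claisen rearrangement ([3,3]-sigmatropic shift) that inverts the prenyl unit to the 1,1-dimethylallyl group; the two ortho carbons are equivalent by symmetry and the para carbon carries the acetyl group, so only one C-alkylated phenol can form after tautomerisation of dienone 4.

Step 3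
Reactants: 5 1-[2,4,6-trihydroxy-3-(2-methylbut-3-en-2-yl)phenyl]ethanone
Product: 6 1-[2-hydroxy-4,6-bis(methoxymethoxy)-3-(2-methylbut-3-en-2-yl)phenyl]ethanone
Conditions: MOMCl (2.2 equiv), i-Pr2NEt, CH2Cl2, 0 °C to rt
Reagents that add atoms: chloromethyl methyl ether (MOMCl), COCCl
Why: O-alkylation (MOM ether formation) in which the non-chelated 4-OH should react first and the 6-OH second, because the 2-OH is wedged between the acetyl group and the quaternary carbon and is held in the hydrogen bond to the carbonyl.

Step 4
Reactants: 7 2,3-dihydroxybenzaldehyde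
Product: 8 2-hydroxy-3-(methoxymethoxy)benzaldehyde
Conditions: NaH (2.2 equiv), DMSO/THF, rt; MOMCl (1.0 equiv), 0 °C; aq NH4Cl
Reagents that add atoms: chloromethyl methyl ether (MOMCl), COCCl
Why: Regioselective O-alkylation of the bis-phenoxide, in which the 2-oxide is delocalised into the ortho formyl group, so the more basic 3-oxide should take the single equivalent of MOMCl.

Step 5
Reactants: 8 2-hydroxy-3-(methoxymethoxy)benzaldehyde
Product: 9 5-bromo-2-hydroxy-3-(methoxymethoxy)benzaldehyde
Conditions: NBS (1.05 equiv), MeCN, 0 °C to rt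
Reagents that add atoms: N-bromosuccinimide (NBS), O=C1CCC(=O)N1Br
Why: Electrophilic aromatic bromination directed para to the free phenol and meta to the formyl group, as in the bromination of ortho-vanillin, under neutral conditions that leave the MOM acetal intact.

Step 6
Reactants: 9 5-bromo-2-hydroxy-3-(methoxymethoxy)benzaldehyde; 10 2-methylprop-1-enylboronic acid
Product: 13 6-bromo-8-(methoxymethoxy)-2,2-dimethyl-2H-chromene, via allylic amine 11 (not isolated), via ortho-quinone methide 12 (not isolated)
Conditions: Bn2NH (0.4 equiv), 1,4-dioxane, 90 °C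
Reagents that add atoms: none
Why: Bn2NH condenses with the aldehyde of 9 to an iminium ion flanked by the phenoxide, the phenol oxygen binds boronic acid 10 as a tetracoordinate boronate, and the 2-methylprop-1-enyl group passes intramolecularly from boron to the iminium carbon (Petasis borono-Mannich reaction), which makes the C4–C3 bond and gives allylic amine 11. At 90 °C the phenoxide of 11 expels Bn2NH, which returns to the cycle, to give ortho-quinone methide 12; this 1-oxatriene closes the pyran ring by a thermal disrotatory oxa-6π electrocyclization that forms the O1–C2 bond and restores the aromatic sextet of the benzene ring. The closest known reaction type is the amine-promoted condensation of salicylaldehydes with alkenylboronic acids to 2H-chromenes. No stereocentre results, because C2 carries two methyl groups and the amine-bearing centre of 11 becomes sp2 in 12. The step needs control over which carbon and which oxygen are joined and chemoselectivity for alkenyl transfer over protodeboronation: the boron–carbon bond fixes the CH end of the alkene to the former aldehyde carbon and the CMe2 end to oxygen, and because the 3-oxygen is masked as its MOM ether only the phenol oxygen next to the aldehyde can tether boron. The aryl bromide and the MOM acetal should be inert to these neutral conditions.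

Step 7
Reactants: 13 6-bromo-8-(methoxymethoxy)-2,2-dimethyl-2H-chromene
Product: 15 8-(methoxymethoxy)-2,2-dimethyl-2H-chromene-6-carbaldehyde, via aryllithium 14 (not isolated)
Conditions: n-BuLi (1.1 equiv), THF, −78 °C; DMF, −78 °C to rt; aq NH4Cl
Reagents that add atoms: N,N-dimethylformamide (DMF), CN(C)C=O
Why: Bromine–lithium exchange, which at −78 °C should outrun ortho-lithiation next to the MOM ether, followed by Bouveault formylation of the aryllithium with DMF.

Step 8
Reactants: 6 1-[2-hydroxy-4,6-bis(methoxymethoxy)-3-(2-methylbut-3-en-2-yl)phenyl]ethanone; 15 8-(methoxymethoxy)-2,2-dimethyl-2H-chromene-6-carbaldehyde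
Product: 16 (E)-1-[2-hydroxy-4,6-bis(methoxymethoxy)-3-(2-methylbut-3-en-2-yl)phenyl]-3-[8-(methoxymethoxy)-2,2-dimethyl-2H-chromen-6-yl]prop-2-en-1-one
Conditions: KOH, EtOH/H2O, rt
Reagents that add atoms: none
Why: Claisen–Schmidt condensation of the methyl ketone enolate with the non-enolisable aldehyde, in which loss of hydroxide from the aldol adduct should give the thermodynamically favoured (E)-enone.

Step 9
Reactants: 16 (E)-1-[2-hydroxy-4,6-bis(methoxymethoxy)-3-(2-methylbut-3-en-2-yl)phenyl]-3-[8-(methoxymethoxy)-2,2-dimethyl-2H-chromen-6-yl]prop-2-en-1-one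
Product: 18 3-hydroxy-5,7-bis(methoxymethoxy)-2-[8-(methoxymethoxy)-2,2-dimethyl-2H-chromen-6-yl]-8-(2-methylbut-3-en-2-yl)-4H-chromen-4-one, via dihydroflavonol 17 (not isolated)
Conditions: H2O2 (30% aq), NaOH, MeOH/THF, 0 °C to rt
Reagents that add atoms: hydrogen peroxide, OO
Why: Algar–Flynn–Oyamada oxidation, in which conjugate addition of the phenoxide and hydroxylation of the resulting enolate by peroxide should give trans-dihydroflavonol 17, which is dehydrogenated in the same medium to the flavonol, while the nucleophilic oxidant leaves the electron-rich chromene and vinyl alkenes untouched.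

Step 10
Reactants: 18 3-hydroxy-5,7-bis(methoxymethoxy)-2-[8-(methoxymethoxy)-2,2-dimethyl-2H-chromen-6-yl]-8-(2-methylbut-3-en-2-yl)-4H-chromen-4-one
Product: 19 broussonol A (3,5,7-trihydroxy-2-(8-hydroxy-2,2-dimethyl-2H-chromen-6-yl)-8-(2-methylbut-3-en-2-yl)-4H-chromen-4-one)
Conditions: HCl (3 M aq), MeOH/THF, 40 °C
Reagents that add atoms: none
Why: Acid-catalysed acetal exchange of the three aryl MOM ethers with methanol, run in dilute acid at mild temperature because the monosubstituted vinyl group and the chromene alkene should protonate much more slowly than the acetals cleave.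

**Compound list**

1 | 2,4,6-trihydroxyacetophenone | CC(=O)c1c(O)cc(O)cc1O | starting material
2 | prenyl bromide (1-bromo-3-methylbut-2-ene) | CC(C)=CCBr | starting material
3 | 1-[2,6-dihydroxy-4-(3-methylbut-2-enoxy)phenyl]ethanone | CC(=O)c1c(O)cc(OCC=C(C)C)cc1O | intermediate
4 | rac-4-acetyl-3,5-dihydroxy-6-(2-methylbut-3-en-2-yl)cyclohexa-2,4-dien-1-one (not isolated) | CC(=O)C1=C(O)C(C(C)(C)C=C)C(=O)C=C1O | intermediate
5 | 1-[2,4,6-trihydroxy-3-(2-methylbut-3-en-2-yl)phenyl]ethanone | CC(=O)c1c(O)cc(O)c(C(C)(C)C=C)c1O | intermediate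
6 | 1-[2-hydroxy-4,6-bis(methoxymethoxy)-3-(2-methylbut-3-en-2-yl)phenyl]ethanone | CC(=O)c1c(OCOC)cc(OCOC)c(C(C)(C)C=C)c1O | intermediate
7 | 2,3-dihydroxybenzaldehyde | O=Cc1cccc(O)c1O | starting material
8 | 2-hydroxy-3-(methoxymethoxy)benzaldehyde | COCOc1cccc(C=O)c1O | intermediate
9 | 5-bromo-2-hydroxy-3-(methoxymethoxy)benzaldehyde | COCOc1cc(Br)cc(C=O)c1O | intermediate
10 | 2-methylprop-1-enylboronic acid | CC(C)=CB(O)O | starting material
11 | rac-4-bromo-2-[1-(dibenzylamino)-3-methylbut-2-enyl]-6-(methoxymethoxy)phenol (not isolated) | COCOc1cc(Br)cc(C(C=C(C)C)N(Cc2ccccc2)Cc2ccccc2)c1O | intermediate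
12 | (6Z)-4-bromo-2-(methoxymethoxy)-6-(3-methylbut-2-enylidene)cyclohexa-2,4-dien-1-one (not isolated) | CC(C)=C/C=C1/C=C(Br)C=C(OCOC)C1=O | intermediate
13 | 6-bromo-8-(methoxymethoxy)-2,2-dimethyl-2H-chromene | COCOc1cc(Br)cc2c1OC(C)(C)C=C2 | intermediate
14 | [8-(methoxymethoxy)-2,2-dimethyl-2H-chromen-6-yl]lithium (not isolated) | [Li]c1cc(OCOC)c2OC(C)(C)C=Cc2c1 | intermediate
15 | 8-(methoxymethoxy)-2,2-dimethyl-2H-chromene-6-carbaldehyde | COCOc1cc(C=O)cc2c1OC(C)(C)C=C2 | intermediate
16 | (E)-1-[2-hydroxy-4,6-bis(methoxymethoxy)-3-(2-methylbut-3-en-2-yl)phenyl]-3-[8-(methoxymethoxy)-2,2-dimethyl-2H-chromen-6-yl]prop-2-en-1-one | COCOc1cc(OCOC)c(C(C)(C)C=C)c(O)c1C(=O)/C=C/c1cc(OCOC)c2OC(C)(C)C=Cc2c1 | intermediate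
17 | rac-(2R,3R)-3-hydroxy-5,7-bis(methoxymethoxy)-2-[8-(methoxymethoxy)-2,2-dimethyl-2H-chromen-6-yl]-8-(2-methylbut-3-en-2-yl)-2,3-dihydro-4H-chromen-4-one (trans; not isolated) | CC1(C)C=Cc2cc(cc(OCOC)c2O1)[C@@H]1[C@H](C(=O)c2c(OCOC)cc(OCOC)c(C(C)(C)C=C)c2O1)O | intermediate
18 | 3-hydroxy-5,7-bis(methoxymethoxy)-2-[8-(methoxymethoxy)-2,2-dimethyl-2H-chromen-6-yl]-8-(2-methylbut-3-en-2-yl)-4H-chromen-4-one | COCOc1cc(OCOC)c(C(C)(C)C=C)c2oc(-c3cc(OCOC)c4OC(C)(C)C=Cc4c3)c(O)c(=O)c12 | intermediate
19 | broussonol A | C=CC(C)(C)c1c(O)cc(O)c2c(=O)c(O)c(-c3cc(O)c4c(c3)C=CC(C)(C)O4)oc12 | target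

**Step count and risks**

Total step count: 10. Longest linear sequence: 7 (steps 4, 5, 6, 7, 8, 9, 10).

The three steps most likely to fail:

Step 9. The phenoxide may close onto the α-carbon in a five-membered mode instead of onto the β-carbon, a diversion favoured by the 6'-alkoxy group, and the alkaline peroxide may degrade the product further. The fallback sets out from chalcone 16. Dehydrogenative cyclisation with DDQ in 1,4-dioxane at reflux should give the flavone 5,7-bis(methoxymethoxy)-2-[8-(methoxymethoxy)-2,2-dimethyl-2H-chromen-6-yl]-8-(2-methylbut-3-en-2-yl)-4H-chromen-4-one F1. Deprotonation at C3 with LiN(i-Pr)2 in THF at −78 °C should give the 3-lithioflavone F2, which is trapped with B(OMe)3 as the dimethyl flavon-3-ylboronate F3 and oxidised in the same flask with H2O2/AcOH. This comes back to the route at 18.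

Step 6. Transfer of the β,β-disubstituted alkenyl group from boron may be slow, so that protodeboronation of the boronic acid and stalling at the aminal stage take over. The fallback sets out from aldehyde 9. Addition of 2-methylprop-1-enylmagnesium bromide (2.5 equiv, THF, 0 °C) should give the diol rac-4-bromo-2-(1-hydroxy-3-methylbut-2-enyl)-6-(methoxymethoxy)phenol F4. Its dehydration in toluene at 110 °C with a trace of PPTS should pass through the same ortho-quinone methide 12 and the same electrocyclization, and comes back to the route at 13.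

Step 2. At the rearrangement temperature the newly freed phenol may add to the vinyl group (dihydrofuran closure), the allyl unit may isomerise further, and the electron-rich triol may decompose. The fallback sets out from ether 3. The rearrangement is run in Ac2O with NaOAc at 150 °C, so that each phenol is acetylated before or as it forms; this should give 2-acetyl-4-(2-methylbut-3-en-2-yl)benzene-1,3,5-triyl triacetate F5. Methanolysis with K2CO3 in MeOH at rt comes back to the route at 5.

**Further compounds**

F1 | step 9 | 5,7-bis(methoxymethoxy)-2-[8-(methoxymethoxy)-2,2-dimethyl-2H-chromen-6-yl]-8-(2-methylbut-3-en-2-yl)-4H-chromen-4-one | COCOc1cc(OCOC)c(C(C)(C)C=C)c2oc(-c3cc(OCOC)c4OC(C)(C)C=Cc4c3)cc(=O)c12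
F2 | step 9 | 3-lithioflavone derived from F1 (not isolated) | COCOc1cc(OCOC)c(C(C)(C)C=C)c2oc(-c3cc(OCOC)c4OC(C)(C)C=Cc4c3)c([Li])c(=O)c12
F3 | step 9 | dimethyl flavon-3-ylboronate derived from F2 (not isolated) | COCOc1cc(OCOC)c(C(C)(C)C=C)c2oc(-c3cc(OCOC)c4OC(C)(C)C=Cc4c3)c(B(OC)OC)c(=O)c12
F4 | step 6 | rac-4-bromo-2-(1-hydroxy-3-methylbut-2-enyl)-6-(methoxymethoxy)phenol | COCOc1cc(Br)cc(C(O)C=C(C)C)c1O
F5 | step 2 | 2-acetyl-4-(2-methylbut-3-en-2-yl)benzene-1,3,5-triyl triacetate | CC(=O)c1c(OC(C)=O)cc(OC(C)=O)c(C(C)(C)C=C)c1OC(C)=O
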